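**Plan**
- Retrosynthesis: cut O1–C2 of the flavanone ring C (intramolecular oxa-Michael addition, with a temporary CO2tBu group on C3); then the C2–C3 bond (Knoevenagel, ring B arrives as an aldehyde) and the C3–CO2tBu bond; then the biaryl bond between flavone C3 and flavanone C6 (Negishi coupling).
- Forward: phloroacetophenone becomes the ring A iodide 5 in four steps; the purchased flavone is benzylated and zincated at C3; the halves are joined; the phenol is unmasked, the β-keto ester and arylidene are installed; ring C is closed last; one hydrogenolysis frees the four phenols.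
- Enabling feature: in ring C, O1 and C2 sit β to the C4 ketone with only the C3 methylene between them. Ring C is therefore the oxa-Michael adduct of an ortho-hydroxyaryl enone, and C3 can carry a traceless ester that activates the acceptor and gives a hydrogen-bonding catalyst a 1,3-dicarbonyl to hold.
- On ring A, O1 lies para to the flavone-bearing C6. Only that phenol is left free (the oxygen next to the flavone is benzylated right after it has directed the iodination), so the 6-linked flavanone is the only possible closure.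
- Stereochemistry: C2 (R) is set in the ring closure by a cinchona thiourea–amine catalyst; the transient C3 centre is erased on decarboxylation, and every later operation is base-free.

Key step: step 10

Assumption 1: the two pseudoenantiomeric cinchona thioureas give opposite configurations at C2; the quinine-derived one is written for the 2R series, and its quinidine-derived pseudoenantiomer replaces it, with nothing else changed, if a pilot run shows the opposite sense.
Assumption 2: the biaryl axis between flavone C3 and flavanone C6 has no descriptor in the target and is treated as not configurationally fixed, so C2 is the only stereocentre to control.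

**Step 1**
Reactants: 1 2',4',6'-trihydroxyacetophenone (anhydrous)
Product: 2 1-[4-(benzyloxy)-2,6-dihydroxyphenyl]ethan-1-one
Conditions: BnOH (1.05 equiv), PPh3, diisopropyl azodicarboxylate, THF, 0 °C to rt
Reagents that add atoms: benzyl alcohol, OCc1ccccc1
Why: The Mitsunobu reaction should etherify the 4-OH alone, because it is the most acidic hydroxyl and the only one not hydrogen-bonded to the acetyl group, and the neutral conditions avoid the C-benzylation that basic alkylation of phloroglucinols risks.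

**Step 2**
Reactants: 2 1-[4-(benzyloxy)-2,6-dihydroxyphenyl]ethan-1-one
Product: 3 1-[4-(benzyloxy)-2-hydroxy-6-(methoxymethoxy)phenyl]ethan-1-one
Conditions: MOMCl (1.1 equiv), iPr2NEt, CH2Cl2, 0 °C to rt
Reagents that add atoms: chloromethyl methyl ether, COCCl
Why: O-Alkylation of one of the two equivalent chelated hydroxyls should stop at the mono-ether, because the remaining hydroxyl is then fully locked in the hydrogen bond to the ketone.

**Step 3**
Reactants: 3 1-[4-(benzyloxy)-2-hydroxy-6-(methoxymethoxy)phenyl]ethan-1-one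
Product: 4 1-[4-(benzyloxy)-2-hydroxy-3-iodo-6-(methoxymethoxy)phenyl]ethan-1-one
Conditions: N-iodosuccinimide (1.05 equiv), DMF, 0 °C to rt, dark
Reagents that add atoms: N-iodosuccinimide, O=C1CCC(=O)N1I
Why: Electrophilic aromatic iodination should go ortho to the free phenol (C3, between OH and OBn), as is usual for 2-hydroxy-4,6-dialkoxyacetophenones, which puts the halogen on the carbon flanked by the two oxygens that end as the 5- and 7-hydroxyls.

**Step 4**
Reactants: 4 1-[4-(benzyloxy)-2-hydroxy-3-iodo-6-(methoxymethoxy)phenyl]ethan-1-one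
Product: 5 1-[2,4-bis(benzyloxy)-3-iodo-6-(methoxymethoxy)phenyl]ethan-1-one
Conditions: BnBr (1.3 equiv), K2CO3, DMF, 60 °C
Reagents that add atoms: benzyl bromide, BrCc1ccccc1
Why: Williamson etherification caps the phenol next to iodine, so that later only the oxygen para to the iodine-bearing carbon can be unmasked.

**Step 5**
Reactants: 6 5-hydroxy-7-methoxy-2-(4-methoxyphenyl)-4H-chromen-4-one (apigenin 7,4'-dimethyl ether)
Product: 7 5-(benzyloxy)-7-methoxy-2-(4-methoxyphenyl)-4H-chromen-4-one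
Conditions: BnBr (1.5 equiv), K2CO3, DMF, 80 °C
Reagents that add atoms: benzyl bromide, BrCc1ccccc1
Why: Williamson etherification under forcing conditions benzylates the chelated 5-OH and so removes the acidic proton before the C3 metalation.

**Step 6**
Reactants: 7 5-(benzyloxy)-7-methoxy-2-(4-methoxyphenyl)-4H-chromen-4-one; 5 1-[2,4-bis(benzyloxy)-3-iodo-6-(methoxymethoxy)phenyl]ethan-1-one
Product: 10 3-[3-acetyl-2,6-bis(benzyloxy)-4-(methoxymethoxy)phenyl]-5-(benzyloxy)-7-methoxy-2-(4-methoxyphenyl)-4H-chromen-4-one, via 3-lithioflavone 8 (not isolated), via flavon-3-ylzinc chloride 9 (not isolated)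
Conditions: 7, LiN(iPr)2 (1.1 equiv), THF, −78 °C; ZnCl2 (1.3 equiv), −78 °C to rt; then 5, Pd2(dba)3 (2.5 mol %), RuPhos (10 mol %), THF, 65 °C
Reagents that add atoms: none
Why: Deprotonation of the flavone at C3 (the vinylic C–H alpha to the C4 carbonyl), transmetalation to zinc and Negishi coupling with a dialkylbiarylphosphine ligand of the kind used for tetra-ortho-substituted biaryls should join the halves, the arylzinc tolerating the enolisable acetyl group.

**Step 7**
Reactants: 10 3-[3-acetyl-2,6-bis(benzyloxy)-4-(methoxymethoxy)phenyl]-5-(benzyloxy)-7-methoxy-2-(4-methoxyphenyl)-4H-chromen-4-one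
Product: 11 3-[3-acetyl-2,6-bis(benzyloxy)-4-hydroxyphenyl]-5-(benzyloxy)-7-methoxy-2-(4-methoxyphenyl)-4H-chromen-4-one
Conditions: HCl (2 M), MeOH–THF, rt
Reagents that add atoms: none
Why: Acid-catalysed acetal cleavage removes the methoxymethyl group, which the ortho carbonyl activates, under conditions that should leave the benzyl ethers and the flavone untouched.

**Step 8**
Reactants: 11 3-[3-acetyl-2,6-bis(benzyloxy)-4-hydroxyphenyl]-5-(benzyloxy)-7-methoxy-2-(4-methoxyphenyl)-4H-chromen-4-one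
Product: 13 tert-butyl 3-{2,4-bis(benzyloxy)-3-[5-(benzyloxy)-7-methoxy-2-(4-methoxyphenyl)-4-oxo-4H-chromen-3-yl]-6-hydroxyphenyl}-3-oxopropanoate, via aryl tert-butyl carbonate 12 (not isolated)
Conditions: Boc2O (1.2 equiv), DMAP (10 mol %), CH2Cl2, rt; solvent exchange; LiN(SiMe3)2 (2.5 equiv), THF, −78 to 0 °C; aq. NH4Cl
Reagents that add atoms: di-tert-butyl dicarbonate, CC(C)(C)OC(=O)OC(=O)OC(C)(C)C
Why: O-Acylation of the phenol followed by a Baker–Venkataraman-type intramolecular O-to-C transfer of the tert-butoxycarbonyl group from the ketone enolate (six-membered transition state) should give the β-keto ester on carbon only and free the phenol again.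

**Step 9**
Reactants: 13 tert-butyl 3-{2,4-bis(benzyloxy)-3-[5-(benzyloxy)-7-methoxy-2-(4-methoxyphenyl)-4-oxo-4H-chromen-3-yl]-6-hydroxyphenyl}-3-oxopropanoate; 14 4-(benzyloxy)benzaldehyde
Product: 15 tert-butyl 2-{2,4-bis(benzyloxy)-3-[5-(benzyloxy)-7-methoxy-2-(4-methoxyphenyl)-4-oxo-4H-chromen-3-yl]-6-hydroxybenzoyl}-3-[4-(benzyloxy)phenyl]prop-2-enoate (alkene isomer mixture, used as obtained)
Conditions: piperidine (10 mol %), AcOH (10 mol %), 4 Å molecular sieves, toluene, rt to 40 °C
Reagents that add atoms: none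
Why: Knoevenagel condensation of the β-keto ester with the aromatic aldehyde under piperidinium acetate catalysis should give the alkylidene β-keto ester, the hydrogen bond of the phenol to the ketone holding back uncatalysed ring closure.

**Step 10**
Reactants: 15 tert-butyl 2-{2,4-bis(benzyloxy)-3-[5-(benzyloxy)-7-methoxy-2-(4-methoxyphenyl)-4-oxo-4H-chromen-3-yl]-6-hydroxybenzoyl}-3-[4-(benzyloxy)phenyl]prop-2-enoate
Product: 18 (2R)-5,7-bis(benzyloxy)-6-[5-(benzyloxy)-7-methoxy-2-(4-methoxyphenyl)-4-oxo-4H-chromen-3-yl]-2-[4-(benzyloxy)phenyl]-2,3-dihydro-4H-chromen-4-one, via tert-butyl flavanone-3-carboxylate 16 (not isolated), via flavanone-3-carboxylic acid 17 (not isolated)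
Conditions: 9-amino(9-deoxy)epi-quinine-derived N-[3,5-bis(trifluoromethyl)phenyl]thiourea (10–20 mol %), toluene, −25 °C; then TsOH·H2O (1 equiv), 80 °C
Reagents that add atoms: none
Why: The quinuclidine nitrogen of the catalyst takes the proton of the only free phenol (the oxygen para to the flavone-bearing carbon of ring A) while the thiourea N–H pair binds the 1,3-dicarbonyl of the alkylidene β-keto ester, and the ion-paired phenoxide adds to the β-carbon in a 6-endo-trig intramolecular oxa-Michael addition that closes ring C and gives the β-keto ester 16. The closest known reaction type is the cinchona thiourea-catalysed cyclisation of 2'-hydroxyaryl alkylidene β-keto esters to 3-carboxyflavanones with acid-promoted decarboxylation in the same flask. The new stereocentre C2 is controlled by the catalyst, which exposes one face of the β-carbon to the tethered phenoxide; the second centre at C3 is transient, and its epimers converge when TsOH cleaves the tert-butyl ester (loss of 2-methylpropene) and the β-keto acid 17 loses CO2 through its enol. The step needs regioselectivity between the two oxygens ortho to the ketone, which is secured because the oxygen next to the flavone is a benzyl ether, so that only the 6-linked flavanone can form. It also needs the chalcone-type acceptor to react in preference to the flavone enone, which is tetrasubstituted, not doubly activated and out of reach of the phenol. The acidic, base-free decarboxylation avoids the retro-oxa-Michael opening that would racemise C2.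

**Step 11**
Reactants: 18 (2R)-5,7-bis(benzyloxy)-6-[5-(benzyloxy)-7-methoxy-2-(4-methoxyphenyl)-4-oxo-4H-chromen-3-yl]-2-[4-(benzyloxy)phenyl]-2,3-dihydro-4H-chromen-4-one
Product: 19 (2R)-5,7-dihydroxy-6-[5-hydroxy-7-methoxy-2-(4-methoxyphenyl)-4-oxo-4H-chromen-3-yl]-2-(4-hydroxyphenyl)-2,3-dihydro-4H-chromen-4-one
Conditions: H2 (1 atm), Pd/C (10 wt % palladium on carbon), EtOAc–MeOH, rt, stopped at full debenzylation
Reagents that add atoms: none
Why: Hydrogenolysis of the four benzyl ethers under neutral conditions should free all phenols without touching C2, because no base is present to open ring C by retro-oxa-Michael reaction.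

**Compound list**
1 | 2',4',6'-trihydroxyacetophenone | CC(=O)c1c(O)cc(O)cc1O | starting material
2 | 1-[4-(benzyloxy)-2,6-dihydroxyphenyl]ethan-1-one | CC(=O)c1c(O)cc(OCc2ccccc2)cc1O | intermediate
3 | 1-[4-(benzyloxy)-2-hydroxy-6-(methoxymethoxy)phenyl]ethan-1-one | CC(=O)c1c(O)cc(OCc2ccccc2)cc1OCOC | intermediate
4 | 1-[4-(benzyloxy)-2-hydroxy-3-iodo-6-(methoxymethoxy)phenyl]ethan-1-one | CC(=O)c1c(O)c(I)c(OCc2ccccc2)cc1OCOC | intermediate
5 | 1-[2,4-bis(benzyloxy)-3-iodo-6-(methoxymethoxy)phenyl]ethan-1-one | CC(=O)c1c(OCc2ccccc2)c(I)c(OCc2ccccc2)cc1OCOC | intermediate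
6 | 5-hydroxy-7-methoxy-2-(4-methoxyphenyl)-4H-chromen-4-one | COc1ccc(cc1)-c1cc(=O)c2c(O)cc(OC)cc2o1 | starting material
7 | 5-(benzyloxy)-7-methoxy-2-(4-methoxyphenyl)-4H-chromen-4-one | COc1ccc(cc1)-c1cc(=O)c2c(OCc3ccccc3)cc(OC)cc2o1 | intermediate
8 | [5-(benzyloxy)-7-methoxy-2-(4-methoxyphenyl)-4-oxo-4H-chromen-3-yl]lithium | COc1ccc(cc1)-c1oc2cc(OC)cc(OCc3ccccc3)c2c(=O)c1[Li] | intermediate
9 | chlorido[5-(benzyloxy)-7-methoxy-2-(4-methoxyphenyl)-4-oxo-4H-chromen-3-yl]zinc | COc1ccc(cc1)-c1oc2cc(OC)cc(OCc3ccccc3)c2c(=O)c1[Zn]Cl | intermediate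
10 | 3-[3-acetyl-2,6-bis(benzyloxy)-4-(methoxymethoxy)phenyl]-5-(benzyloxy)-7-methoxy-2-(4-methoxyphenyl)-4H-chromen-4-one | COc1ccc(cc1)-c1oc2cc(OC)cc(OCc3ccccc3)c2c(=O)c1-c1c(OCc2ccccc2)c(C(C)=O)c(OCOC)cc1OCc1ccccc1 | intermediate
11 | 3-[3-acetyl-2,6-bis(benzyloxy)-4-hydroxyphenyl]-5-(benzyloxy)-7-methoxy-2-(4-methoxyphenyl)-4H-chromen-4-one | COc1ccc(cc1)-c1oc2cc(OC)cc(OCc3ccccc3)c2c(=O)c1-c1c(OCc2ccccc2)c(C(C)=O)c(O)cc1OCc1ccccc1 | intermediate
12 | 2-acetyl-3,5-bis(benzyloxy)-4-[5-(benzyloxy)-7-methoxy-2-(4-methoxyphenyl)-4-oxo-4H-chromen-3-yl]phenyl tert-butyl carbonate | COc1ccc(cc1)-c1oc2cc(OC)cc(OCc3ccccc3)c2c(=O)c1-c1c(OCc2ccccc2)c(C(C)=O)c(OC(=O)OC(C)(C)C)cc1OCc1ccccc1 | intermediate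
13 | tert-butyl 3-{2,4-bis(benzyloxy)-3-[5-(benzyloxy)-7-methoxy-2-(4-methoxyphenyl)-4-oxo-4H-chromen-3-yl]-6-hydroxyphenyl}-3-oxopropanoate | COc1ccc(cc1)-c1oc2cc(OC)cc(OCc3ccccc3)c2c(=O)c1-c1c(OCc2ccccc2)c(C(=O)CC(=O)OC(C)(C)C)c(O)cc1OCc1ccccc1 | intermediate
14 | 4-(benzyloxy)benzaldehyde | O=Cc1ccc(OCc2ccccc2)cc1 | starting material
15 | tert-butyl 2-{2,4-bis(benzyloxy)-3-[5-(benzyloxy)-7-methoxy-2-(4-methoxyphenyl)-4-oxo-4H-chromen-3-yl]-6-hydroxybenzoyl}-3-[4-(benzyloxy)phenyl]prop-2-enoate (alkene isomer mixture) | COc1ccc(cc1)-c1oc2cc(OC)cc(OCc3ccccc3)c2c(=O)c1-c1c(OCc2ccccc2)c(C(=O)C(=Cc2ccc(OCc3ccccc3)cc2)C(=O)OC(C)(C)C)c(O)cc1OCc1ccccc1 | intermediate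
16 | tert-butyl (2R)-5,7-bis(benzyloxy)-6-[5-(benzyloxy)-7-methoxy-2-(4-methoxyphenyl)-4-oxo-4H-chromen-3-yl]-2-[4-(benzyloxy)phenyl]-4-oxo-3,4-dihydro-2H-chromene-3-carboxylate (both C3 epimers) | COc1ccc(-c2oc3cc(OC)cc(OCc4ccccc4)c3c(=O)c2-c2c(OCc3ccccc3)cc3c(c2OCc2ccccc2)C(=O)C(C(=O)OC(C)(C)C)[C@H](c2ccc(OCc4ccccc4)cc2)O3)cc1 | intermediate
17 | (2R)-5,7-bis(benzyloxy)-6-[5-(benzyloxy)-7-methoxy-2-(4-methoxyphenyl)-4-oxo-4H-chromen-3-yl]-2-[4-(benzyloxy)phenyl]-4-oxo-3,4-dihydro-2H-chromene-3-carboxylic acid (both C3 epimers) | COc1ccc(-c2oc3cc(OC)cc(OCc4ccccc4)c3c(=O)c2-c2c(OCc3ccccc3)cc3c(c2OCc2ccccc2)C(=O)C(C(=O)O)[C@H](c2ccc(OCc4ccccc4)cc2)O3)cc1 | intermediate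
18 | (2R)-5,7-bis(benzyloxy)-6-[5-(benzyloxy)-7-methoxy-2-(4-methoxyphenyl)-4-oxo-4H-chromen-3-yl]-2-[4-(benzyloxy)phenyl]-2,3-dihydro-4H-chromen-4-one | COc1ccc(-c2oc3cc(OC)cc(OCc4ccccc4)c3c(=O)c2-c2c(OCc3ccccc3)cc3c(c2OCc2ccccc2)C(=O)C[C@H](c2ccc(OCc4ccccc4)cc2)O3)cc1 | intermediate
19 | (2R)-5,7-dihydroxy-6-[5-hydroxy-7-methoxy-2-(4-methoxyphenyl)-4-oxo-4H-chromen-3-yl]-2-(4-hydroxyphenyl)-2,3-dihydro-4H-chromen-4-one | COc1ccc(-c2oc3cc(OC)cc(O)c3c(=O)c2-c2c(O)cc3c(c2O)C(=O)C[C@H](c2ccc(O)cc2)O3)cc1 | target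

**Totals**
Total step count: 11. Longest linear sequence: 10 steps (steps 1, 2, 3, 4, 6, 7, 8, 9, 10, 11).

**Steps most likely to fail**

Step 6. Transmetalation and reductive elimination at two doubly ortho-flanked carbons may be so slow that protodemetalation of the zinc reagent and reduction of the iodide outrun the coupling. The fallback reverses the polarity and uses a Suzuki–Miyaura coupling. It sets out from 7 and 5. Lithiation of 7 as before and quenching with I2 should give 5-(benzyloxy)-3-iodo-7-methoxy-2-(4-methoxyphenyl)-4H-chromen-4-one F1. Miyaura borylation of 5 (B2pin2, Pd(dppf)Cl2, KOAc, dioxane, 90 °C) should give 1-[2,4-bis(benzyloxy)-6-(methoxymethoxy)-3-(4,4,5,5-tetramethyl-1,3,2-dioxaborolan-2-yl)phenyl]ethan-1-one F2. Coupling of the two (Pd(OAc)2, SPhos, K3PO4, toluene–water, 90 °C) returns to 10.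

Step 10. Facial selectivity may be poor, because the flavone carbonyl can compete for the thiourea, the flanking benzyloxy group can distort substrate binding and the two alkene isomers of 15 may cyclise with different selectivity; the hot acid stage may also erode the result through benzyl ether loss or ring opening. The fallback sets the stereocentre by C–C bond formation on a preformed chromone and sets out from 11. Heating 11 with N,N-dimethylformamide dimethyl acetal (toluene, 100 °C) should give 3-{3-[(2E)-3-(dimethylamino)prop-2-enoyl]-2,6-bis(benzyloxy)-4-hydroxyphenyl}-5-(benzyloxy)-7-methoxy-2-(4-methoxyphenyl)-4H-chromen-4-one F3. Treatment with HCl in CH2Cl2 should close it to 5,7-bis(benzyloxy)-6-[5-(benzyloxy)-7-methoxy-2-(4-methoxyphenyl)-4-oxo-4H-chromen-3-yl]-4H-chromen-4-one F4. Asymmetric 1,4-addition of 4-(benzyloxy)phenylboronic acid ([Rh(OH)(cod)]2, an electron-poor atropisomeric bisphosphine of the MeO-BIPHEP family in the enantiomeric series that gives 2R, toluene–water) returns to 18.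

Step 9. Ring closure may start during the condensation without the chiral catalyst, or the condensation may stall at the hindered β-keto ester. The fallback installs the arylidene before the phenol is unmasked and sets out from 10. C-Acylation of the enolate of 10 (LiN(SiMe3)2, tert-butyl 1H-imidazole-1-carboxylate, THF, −78 °C) should give tert-butyl 3-{2,4-bis(benzyloxy)-3-[5-(benzyloxy)-7-methoxy-2-(4-methoxyphenyl)-4-oxo-4H-chromen-3-yl]-6-(methoxymethoxy)phenyl}-3-oxopropanoate F5. Condensation with 14 under forcing conditions (TiCl4, pyridine, THF, or piperidinium acetate with azeotropic removal of water) should give tert-butyl 2-{2,4-bis(benzyloxy)-3-[5-(benzyloxy)-7-methoxy-2-(4-methoxyphenyl)-4-oxo-4H-chromen-3-yl]-6-(methoxymethoxy)benzoyl}-3-[4-(benzyloxy)phenyl]prop-2-enoate F6. Removal of the methoxymethyl group with dilute HCl in MeOH–THF at 0 °C, where the phenol stays neutral, returns to 15.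

**Further compounds**
F1 | step 6 | 5-(benzyloxy)-3-iodo-7-methoxy-2-(4-methoxyphenyl)-4H-chromen-4-one | COc1ccc(cc1)-c1oc2cc(OC)cc(OCc3ccccc3)c2c(=O)c1I
F2 | step 6 | 1-[2,4-bis(benzyloxy)-6-(methoxymethoxy)-3-(4,4,5,5-tetramethyl-1,3,2-dioxaborolan-2-yl)phenyl]ethan-1-one | CC(=O)c1c(OCc2ccccc2)c(B2OC(C)(C)C(C)(C)O2)c(OCc2ccccc2)cc1OCOC
F3 | step 10 | 3-{3-[(2E)-3-(dimethylamino)prop-2-enoyl]-2,6-bis(benzyloxy)-4-hydroxyphenyl}-5-(benzyloxy)-7-methoxy-2-(4-methoxyphenyl)-4H-chromen-4-one | COc1ccc(cc1)-c1oc2cc(OC)cc(OCc3ccccc3)c2c(=O)c1-c1c(OCc2ccccc2)c(C(=O)/C=C/N(C)C)c(O)cc1OCc1ccccc1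
F4 | step 10 | 5,7-bis(benzyloxy)-6-[5-(benzyloxy)-7-methoxy-2-(4-methoxyphenyl)-4-oxo-4H-chromen-3-yl]-4H-chromen-4-one | COc1ccc(-c2oc3cc(OC)cc(OCc4ccccc4)c3c(=O)c2-c2c(OCc3ccccc3)cc3occc(=O)c3c2OCc2ccccc2)cc1
F5 | step 9 | tert-butyl 3-{2,4-bis(benzyloxy)-3-[5-(benzyloxy)-7-methoxy-2-(4-methoxyphenyl)-4-oxo-4H-chromen-3-yl]-6-(methoxymethoxy)phenyl}-3-oxopropanoate | COc1ccc(cc1)-c1oc2cc(OC)cc(OCc3ccccc3)c2c(=O)c1-c1c(OCc2ccccc2)c(C(=O)CC(=O)OC(C)(C)C)c(OCOC)cc1OCc1ccccc1
F6 | step 9 | tert-butyl 2-{2,4-bis(benzyloxy)-3-[5-(benzyloxy)-7-methoxy-2-(4-methoxyphenyl)-4-oxo-4H-chromen-3-yl]-6-(methoxymethoxy)benzoyl}-3-[4-(benzyloxy)phenyl]prop-2-enoate (alkene isomer mixture) | COc1ccc(cc1)-c1oc2cc(OC)cc(OCc3ccccc3)c2c(=O)c1-c1c(OCc2ccccc2)c(C(=O)C(=Cc2ccc(OCc3ccccc3)cc2)C(=O)OC(C)(C)C)c(OCOC)cc1OCc1ccccc1
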